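## Retrosynthetic overview

1. The cyclohexenone, the only ring of the target, is closed last by forming C5–C6: an intramolecular aldol of the methyl ketone of an acyclic (Z)-ene-dione onto the fatty-acyl ketone. This is the aldol that closes the polyketide chain in the presumed biogenesis; C5 is set from the C4 silyl ether.
2. The (Z)-ene-dione comes from a 2,5-disubstituted furan used as a latent cis-enedione: oxidative ring expansion to a pyranone (a temporary ring, formed first), carbonyl reduction (sets C4), silylation, ring opening and oxidation of the relay carbinol.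
3. The (R)-furyl carbinol comes from asymmetric transfer hydrogenation of the 2-acyl-5-methylfuran made from 2-methylfuran and (E)-icos-17-enoic acid.
4. (E)-Icos-17-enoic acid comes from 16-bromohexadecanoic acid and but-1-yne, followed by dissolving-metal reduction (E-alkene).
5. Ring order: dihydropyran (made, later opened), then the carbocycle.

Numbering and assumption: ring atoms are C1 (C=O), C2=C3, C4 (CHOH), C5 (C(OH)R), C6 (CH2). The target SMILES is read as the trans-(4S,5S) diol with a (16E) side chain. 16-Bromohexadecanoic acid, but-1-yne and 2-methylfuran are taken as catalogue starting materials.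

## Route

Step 1
Reactants: 1 16-bromohexadecanoic acid; 2 but-1-yne
Product: 4 icos-17-ynoic acid, via lithium but-1-yn-1-ide 3 (not isolated)
Conditions: n-BuLi (3.2 equiv), THF, −78 °C; add 1, DMPU, −78 °C → rt; then 1 M HCl
Reagents that add atoms: none
Why: Acetylide alkylation (SN2) of the primary bromide, the first equivalent of acetylide only forming the lithium carboxylate, assembles the whole C20 chain; no stereocentre is formed.

Step 2
Reactants: 4 icos-17-ynoic acid
Product: 5 (17E)-icos-17-enoic acid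
Conditions: Li, NH3(l)/THF, −33 °C; then NH4Cl
Reagents that add atoms: none
Why: Dissolving-metal reduction of the internal alkyne through the trans vinyl radical anion gives only the E-alkene while the carboxylate is inert, which fixes the (16E) geometry of the side chain.

Step 3
Reactants: 5 (17E)-icos-17-enoic acid; 6 2-methylfuran
Product: 8 (17E)-1-(5-methylfuran-2-yl)icos-17-en-1-one, via mixed trifluoroacetic anhydride 7 (not isolated)
Conditions: (CF3CO)2O, CH2Cl2, 0 °C; then 6, 0 °C → rt
Reagents that add atoms: none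
Why: Friedel–Crafts acylation of the electron-rich furan at its free α-position by the mixed anhydride needs no Lewis acid, so the isolated E-alkene is left alone.

Step 4
Reactants: 8 (17E)-1-(5-methylfuran-2-yl)icos-17-en-1-one
Product: 9 (1R,17E)-1-(5-methylfuran-2-yl)icos-17-en-1-ol
Conditions: RuCl[(R,R)-TsDPEN](p-cymene) (1 mol %), HCO2H/Et3N (5:2), CH2Cl2, 30 °C
Reagents that add atoms: none
Why: Noyori asymmetric transfer hydrogenation, in which the (R,R)-ligated ruthenium hydride reduces the furyl (aryl-type) ketone from one face to give the (R)-carbinol in high ee, leaves isolated alkenes untouched.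

Step 5
Reactants: 9 (1R,17E)-1-(5-methylfuran-2-yl)icos-17-en-1-ol
Product: 11 (2R,6S)-6-methoxy-6-methyl-2-[(16E)-nonadec-16-en-1-yl]-2H-pyran-3(6H)-one, via hemiketal pyranone 10 (not isolated)
Conditions: VO(acac)2 (3 mol %), t-BuOOH, CH2Cl2, 0 °C → rt; then CH(OMe)3, MeOH, PPTS (cat.), rt
Reagents that add atoms: tert-butyl hydroperoxide CC(C)(C)OO; trimethyl orthoformate COC(OC)OC
Why: Achmatowicz oxidative ring expansion (hydroxyl-directed, so the remote alkene is ignored) unveils the latent cis-enedione as its pyranone hemiketal with the carbinol centre intact, and thermodynamic ketalisation gives the anomer with axial OMe trans to the C2 chain.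

Step 6
Reactants: 11 (2R,6S)-6-methoxy-6-methyl-2-[(16E)-nonadec-16-en-1-yl]-2H-pyran-3(6H)-one
Product: 12 (2R,3S,6S)-6-methoxy-6-methyl-2-[(16E)-nonadec-16-en-1-yl]-3,6-dihydro-2H-pyran-3-ol
Conditions: NaBH4, CeCl3·7H2O, MeOH/CH2Cl2, −78 °C
Reagents that add atoms: none
Why: Luche 1,2-reduction delivers hydride pseudoaxially on the face opposite the axial anomeric methoxy group, giving the equatorial (3S)-allylic alcohol trans to the C2 chain; this centre becomes C4 of the target.

Step 7
Reactants: 12 (2R,3S,6S)-6-methoxy-6-methyl-2-[(16E)-nonadec-16-en-1-yl]-3,6-dihydro-2H-pyran-3-ol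
Product: 13 tert-butyl{[(2R,3S,6S)-6-methoxy-6-methyl-2-[(16E)-nonadec-16-en-1-yl]-3,6-dihydro-2H-pyran-3-yl]oxy}dimethylsilane
Conditions: TBSCl, imidazole, DMF, rt
Reagents that add atoms: tert-butyldimethylsilyl chloride CC(C)(C)[Si](C)(C)Cl
Why: Standard silylation of the only free hydroxyl puts a bulky, non-chelating group on the future C4 oxygen.

Step 8
Reactants: 13 tert-butyl{[(2R,3S,6S)-6-methoxy-6-methyl-2-[(16E)-nonadec-16-en-1-yl]-3,6-dihydro-2H-pyran-3-yl]oxy}dimethylsilane
Product: 15 (3Z,5S,22E)-5-[(tert-butyldimethylsilyl)oxy]pentacosa-3,22-diene-2,6-dione, via pyranol hemiketal 14 (not isolated)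
Conditions: PPTS, acetone/H2O, rt; then Dess–Martin periodinane, NaHCO3, CH2Cl2, 0 °C → rt
Reagents that add atoms: water O
Why: Mild hydrolysis of the allylic mixed ketal gives the hemiketal, whose ring-opened δ-hydroxy enone tautomer undergoes Dess–Martin oxidation to the long-chain ketone under neutral conditions, erasing the relay stereocentre and leaving the (Z)-ene-dione with the C4 silyl ether.

Step 9
Reactants: 15 (3Z,5S,22E)-5-[(tert-butyldimethylsilyl)oxy]pentacosa-3,22-diene-2,6-dione
Product: 18 (4S,5S)-4-[(tert-butyldimethylsilyl)oxy]-5-hydroxy-5-[(16E)-nonadec-16-en-1-yl]cyclohex-2-en-1-one, via silyl dienol ether 16 (not isolated), via bis-silyl aldol adduct 17 (not isolated)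
Conditions: TMSOTf (2.0 equiv), Et3N (1.2 equiv), CH2Cl2, −78 → −30 °C; then aq. citric acid, THF, 0 °C
Reagents that add atoms: none
Why: Intramolecular Mukaiyama aldol (6-enolendo-exo-trig) copying the polyketide ring closure: TMSOTf silylates the more Lewis-basic enone carbonyl and Et3N removes a methyl proton (the doubly activated ring C4–H is held near the alkene plane by allylic 1,3-strain and shielded by OTBS), and the 2-silyloxydiene adds to the silyl-activated, non-chelated ketone through a Cornforth-type transition state (C–OTBS pseudoaxial and anti to the carbonyl oxygen, chain equatorial) that puts the new tertiary oxygen trans to OTBS, setting (5S) from (4S).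

Step 10
Reactants: 18 (4S,5S)-4-[(tert-butyldimethylsilyl)oxy]-5-hydroxy-5-[(16E)-nonadec-16-en-1-yl]cyclohex-2-en-1-one
Product: 19 (4S,5S)-4,5-dihydroxy-5-[(16E)-nonadec-16-en-1-yl]cyclohex-2-en-1-one
Conditions: HF·pyridine, pyridine/THF, 0 °C → rt
Reagents that add atoms: none
Why: Buffered, non-basic fluoride desilylation frees the C4 hydroxyl without β-elimination of the tertiary aldol hydroxyl and without touching either stereocentre.

## Compound list

1 | 16-bromohexadecanoic acid | OC(=O)CCCCCCCCCCCCCCCBr | starting material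
2 | but-1-yne | CCC#C | starting material
3 | lithium but-1-yn-1-ide | [Li]C#CCC | intermediate (not isolated)
4 | icos-17-ynoic acid | CCC#CCCCCCCCCCCCCCCCC(=O)O | intermediate
5 | (17E)-icos-17-enoic acid | CC/C=C/CCCCCCCCCCCCCCCC(=O)O | intermediate
6 | 2-methylfuran | Cc1ccco1 | starting material
7 | (17E)-icos-17-enoic trifluoroacetic anhydride | CC/C=C/CCCCCCCCCCCCCCCC(=O)OC(=O)C(F)(F)F | intermediate (not isolated)
8 | (17E)-1-(5-methylfuran-2-yl)icos-17-en-1-one | CC/C=C/CCCCCCCCCCCCCCCC(=O)c1ccc(C)o1 | intermediate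
9 | (1R,17E)-1-(5-methylfuran-2-yl)icos-17-en-1-ol | CC/C=C/CCCCCCCCCCCCCCC[C@@H](O)c1ccc(C)o1 | intermediate
10 | (2R)-6-hydroxy-6-methyl-2-[(16E)-nonadec-16-en-1-yl]-2H-pyran-3(6H)-one (anomers) | CC/C=C/CCCCCCCCCCCCCCC[C@H]1OC(C)(O)C=CC1=O | intermediate (not isolated)
11 | (2R,6S)-6-methoxy-6-methyl-2-[(16E)-nonadec-16-en-1-yl]-2H-pyran-3(6H)-one | CC/C=C/CCCCCCCCCCCCCCC[C@H]1O[C@](C)(OC)C=CC1=O | intermediate
12 | (2R,3S,6S)-6-methoxy-6-methyl-2-[(16E)-nonadec-16-en-1-yl]-3,6-dihydro-2H-pyran-3-ol | CC/C=C/CCCCCCCCCCCCCCC[C@H]1O[C@](C)(OC)C=C[C@@H]1O | intermediate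
13 | tert-butyl{[(2R,3S,6S)-6-methoxy-6-methyl-2-[(16E)-nonadec-16-en-1-yl]-3,6-dihydro-2H-pyran-3-yl]oxy}dimethylsilane | CC/C=C/CCCCCCCCCCCCCCC[C@H]1O[C@](C)(OC)C=C[C@@H]1O[Si](C)(C)C(C)(C)C | intermediate
14 | (5S,6R)-5-[(tert-butyldimethylsilyl)oxy]-2-methyl-6-[(16E)-nonadec-16-en-1-yl]-5,6-dihydro-2H-pyran-2-ol (anomers, in equilibrium with the open hydroxy enone) | CC/C=C/CCCCCCCCCCCCCCC[C@H]1OC(C)(O)C=C[C@@H]1O[Si](C)(C)C(C)(C)C | intermediate (not isolated)
15 | (3Z,5S,22E)-5-[(tert-butyldimethylsilyl)oxy]pentacosa-3,22-diene-2,6-dione | CC/C=C/CCCCCCCCCCCCCCCC(=O)[C@@H](O[Si](C)(C)C(C)(C)C)/C=C\C(C)=O | intermediate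
16 | (3Z,5S,22E)-5-[(tert-butyldimethylsilyl)oxy]-2-[(trimethylsilyl)oxy]pentacosa-1,3,22-trien-6-one | CC/C=C/CCCCCCCCCCCCCCCC(=O)[C@@H](O[Si](C)(C)C(C)(C)C)/C=C\C(=C)O[Si](C)(C)C | intermediate (not isolated)
17 | (4S,5S)-4-[(tert-butyldimethylsilyl)oxy]-5-[(16E)-nonadec-16-en-1-yl]-5-[(trimethylsilyl)oxy]cyclohex-2-en-1-one | CC/C=C/CCCCCCCCCCCCCCC[C@]1(O[Si](C)(C)C)CC(=O)C=C[C@@H]1O[Si](C)(C)C(C)(C)C | intermediate (not isolated)
18 | (4S,5S)-4-[(tert-butyldimethylsilyl)oxy]-5-hydroxy-5-[(16E)-nonadec-16-en-1-yl]cyclohex-2-en-1-one | CC/C=C/CCCCCCCCCCCCCCC[C@]1(O)CC(=O)C=C[C@@H]1O[Si](C)(C)C(C)(C)C | intermediate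
19 | (4S,5S)-4,5-dihydroxy-5-[(16E)-nonadec-16-en-1-yl]cyclohex-2-en-1-one | CC/C=C/CCCCCCCCCCCCCCC[C@]1(O)CC(=O)C=C[C@@H]1O | target

## Step count and fallbacks

Total step count: 10. Longest linear sequence: 10 (fully linear from 1).

The three steps most likely to fail are steps 9, 5 and 3.

**Step 9 (ring-closing aldol).** The soft enolisation could pick the wrong ketone or erode C4, or TMSOTf could be too weak to drive addition to a ketone. The fallback builds the nucleophile before the C5 ketone exists, so that no base ever meets the ene-dione. It sets out from 14, this time isolated after the hydrolysis half of step 8. LiN(i-Pr)2 (2.2 equiv, THF, −78 °C) forms the alkoxide of the ring-opened hydroxy enone and its kinetic methyl enolate. i-Pr3SiOTf (1.05 equiv) silylates the enolate oxygen in preference to the hindered secondary alkoxide and gives the silyl dienol ether alcohol F1. Dess–Martin periodinane with pyridine oxidises the free carbinol to the silyl dienol ether ketone F2. BF3·OEt2 in CH2Cl2 at −78 °C then effects a base-free Mukaiyama aldol with the same Cornforth-type control. The fallback comes back to the route at 18.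

**Step 5 (Achmatowicz ring expansion and ketalisation).** The tertiary hemiketal may eliminate or ketalise poorly under acid. The fallback masks the anomeric hydroxyl as an ester instead of a ketal and unmasks it with base instead of acid. It sets out from 10, isolated. Ac2O, Et3N and DMAP give the anomeric acetate F3. NaBH4/CeCl3·7H2O gives the allylic alcohol acetate F4. TBSCl/imidazole gives the silyl ether acetate F5. K2CO3 in MeOH at 0 °C removes the acetate, and the fallback comes back to the route at 14, which is oxidised as in step 8.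

**Step 3 (acylation of 2-methylfuran).** Trifluoroacetic acid may polymerise the furan or add to the alkene. The fallback reverses the polarity: a nucleophilic furan attacks an acyl electrophile. It sets out from 5. 1,1′-Carbonyldiimidazole followed by MeNHOMe·HCl gives the Weinreb amide F6. (5-Methylfuran-2-yl)lithium F7, made from 6 with n-BuLi in THF at 0 °C, adds at −78 °C. The fallback comes back to the route at 8.

## Further compounds

F1 | step 9 | (3Z,5S,6R,22E)-5-[(tert-butyldimethylsilyl)oxy]-2-[(triisopropylsilyl)oxy]pentacosa-1,3,22-trien-6-ol | CC/C=C/CCCCCCCCCCCCCCC[C@@H](O)[C@@H](O[Si](C)(C)C(C)(C)C)/C=C\C(=C)O[Si](C(C)C)(C(C)C)C(C)C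
F2 | step 9 | (3Z,5S,22E)-5-[(tert-butyldimethylsilyl)oxy]-2-[(triisopropylsilyl)oxy]pentacosa-1,3,22-trien-6-one | CC/C=C/CCCCCCCCCCCCCCCC(=O)[C@@H](O[Si](C)(C)C(C)(C)C)/C=C\C(=C)O[Si](C(C)C)(C(C)C)C(C)C
F3 | step 5 | (2R)-6-acetoxy-6-methyl-2-[(16E)-nonadec-16-en-1-yl]-2H-pyran-3(6H)-one (anomers) | CC/C=C/CCCCCCCCCCCCCCC[C@H]1OC(C)(OC(C)=O)C=CC1=O
F4 | step 5 | (2R,3S)-6-acetoxy-6-methyl-2-[(16E)-nonadec-16-en-1-yl]-3,6-dihydro-2H-pyran-3-ol (anomers) | CC/C=C/CCCCCCCCCCCCCCC[C@H]1OC(C)(OC(C)=O)C=C[C@@H]1O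
F5 | step 5 | (2R,3S)-6-acetoxy-3-[(tert-butyldimethylsilyl)oxy]-6-methyl-2-[(16E)-nonadec-16-en-1-yl]-3,6-dihydro-2H-pyran (anomers) | CC/C=C/CCCCCCCCCCCCCCC[C@H]1OC(C)(OC(C)=O)C=C[C@@H]1O[Si](C)(C)C(C)(C)C
F6 | step 3 | (17E)-N-methoxy-N-methylicos-17-enamide | CC/C=C/CCCCCCCCCCCCCCCC(=O)N(C)OC
F7 | step 3 | (5-methylfuran-2-yl)lithium | [Li]c1ccc(C)o1
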